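**Retrosynthetic overview**
1. Target ⇐ 2,5-dimethoxyquinone (hydrolysis of the methoxy group next to the side chain) ⇐ tetramethoxyarene cis-decalol (oxidative demethylation).
2. C10–H ⇐ hydroxyl-directed hydrogenation of a C1=C10 allylic alcohol; key C5–O bond ⇐ singlet-oxygen ene reaction on the tetrasubstituted C5=C10 alkene.
3. C5=C10 alkene with C8 and C9 set ⇐ 1,2-H/1,2-Me shift cascade launched from a drimane C8 tertiary formate.
4. Aryl–C11 bond ⇐ Negishi coupling of a C11 iodide with the arylzinc from 1,2,4,5-tetramethoxybenzene; iodide and formate ⇐ alkoxy-radical fragmentation of sclareolide lactol.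
5. Ring order: both carbocycles come intact from (+)-sclareolide (lactone carbon C12 is excised, no ring is built); the quinone is unveiled last.

Assumption: positions follow the drimane numbering of sclareolide (in the target C5 is the carbinol carbon, C10 the ring-fusion CH, C9 the quaternary carbon, C8 the CHMe, C11 the benzylic CH2), α is the face opposite to the C10 methyl group of sclareolide, and all reagents named are commercial.

**Route**

Step 1
Reactants: 1 (+)-sclareolide
Product: 2 sclareolide lactol (anomer mixture)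
Conditions: i-Bu2AlH, CH2Cl2, −78 °C; aqueous work-up
Reagents that add atoms: none
Why: Partial reduction of the γ-lactone by one hydride equivalent at low temperature (DIBAL reduction) stops at the aluminium hemiacetal and touches no stereocentre of the decalin.

Step 2
Reactants: 2 sclareolide lactol
Product: 4 (1R,2R,4aS,8aS)-1-(iodomethyl)-2,5,5,8a-tetramethyldecahydronaphthalen-2-yl formate, via lactol hypoiodite 3 (not isolated)
Conditions: PhI(OAc)2, I2, cyclohexane, hν (tungsten lamp), rt
Reagents that add atoms: iodine, II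
Why: Suárez hypoiodite reaction, in which the anomeric alkoxy radical undergoes β-scission of the C11–C12 bond to leave the C8 tertiary formate and a primary C11 radical that is capped by iodine, so C12 is excised without touching C5, C8, C9 or C10.

Step 3
Reactants: 4 (1R,2R,4aS,8aS)-1-(iodomethyl)-2,5,5,8a-tetramethyldecahydronaphthalen-2-yl formate; 5 1,2,4,5-tetramethoxybenzene
Product: 8 (1R,2R,4aS,8aS)-2,5,5,8a-tetramethyl-1-[(2,3,5,6-tetramethoxyphenyl)methyl]decahydronaphthalen-2-yl formate, via aryllithium 6 (not isolated), via arylzinc chloride 7 (not isolated)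
Conditions: 5, n-BuLi, THF, 0 °C → rt; ZnCl2, 0 °C; then 4, Ni(acac)2 (10 mol %), 4-(trifluoromethyl)styrene, THF/NMP, −15 °C → rt
Reagents that add atoms: none
Why: Nickel-catalysed Negishi sp3–sp2 coupling of a primary alkyl iodide with an arylzinc halide made by lithiation of 5 between two methoxy groups, in which the electron-poor styrene speeds reductive elimination over β-hydride elimination and the non-basic zinc reagent spares the tertiary formate; no stereocentre is formed.

Step 4
Reactants: 8 (1R,2R,4aS,8aS)-2,5,5,8a-tetramethyl-1-[(2,3,5,6-tetramethoxyphenyl)methyl]decahydronaphthalen-2-yl formate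
Product: 9 1,2,4,5-tetramethoxy-3-{[(1R,2S)-1,2,5,5-tetramethyl-1,2,3,4,5,6,7,8-octahydronaphthalen-1-yl]methyl}benzene
Conditions: BF3·OEt2 (0.5 equiv), CH2Cl2, −78 → −20 °C
Reagents that add atoms: none
Why: Proposed new method: BF3 bound to the formyl oxygen heterolyses the tertiary C8–O bond (a tertiary formate, not the usual 8(12)-alkene, is the cation source), and the C8 cation relays through two suprafacial antiperiplanar 1,2-shifts, H9α to C8 (sets C8 with the methyl β) and the C10 β-methyl to C9 (sets the C9 quaternary centre with the arylmethyl group α), before loss of the C5 proton gives the tetrasubstituted C5=C10 alkene and HCO2H·BF3 turns the Lewis acid over; the closest known reaction type is the BF3-promoted friedo-type rearrangement of drim-8(12)-enyl arenes, joined to the Lewis-acid E1 cleavage of tertiary esters.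

Step 5
Reactants: 9 1,2,4,5-tetramethoxy-3-{[(1R,2S)-1,2,5,5-tetramethyl-1,2,3,4,5,6,7,8-octahydronaphthalen-1-yl]methyl}benzene
Product: 11 (1R,2S,4aR)-1,2,5,5-tetramethyl-1-[(2,3,5,6-tetramethoxyphenyl)methyl]-1,2,3,4,4a,5,6,7-octahydronaphthalen-4a-ol, via allylic hydroperoxide 10 (not isolated)
Conditions: O2, tetraphenylporphyrin (cat.), hν (visible), CH2Cl2, −30 °C; then PPh3, −30 °C → rt
Reagents that add atoms: dioxygen, O=O
Why: Schenck ene reaction followed by phosphine reduction, in which singlet oxygen is expected to add from the α face (the β-methyl groups at C4, C8 and C9 always leave one (pseudo)axial methyl on the β face, whereas the half-chair with the arylmethyl group pseudo-equatorial has a clear α face), to remove the pseudo-axial C1 hydrogen geminal to the bulkier C9 centre (large-group effect) and so to form the C5–O bond suprafacially with the alkene moving to C1=C10, which sets C5 with oxygen α; PPh3 cleaves only the O–O bond.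

Step 6
Reactants: 11 (1R,2S,4aR)-1,2,5,5-tetramethyl-1-[(2,3,5,6-tetramethoxyphenyl)methyl]-1,2,3,4,4a,5,6,7-octahydronaphthalen-4a-ol
Product: 12 (1R,2S,4aS,8aS)-1,2,5,5-tetramethyl-1-[(2,3,5,6-tetramethoxyphenyl)methyl]decahydronaphthalen-4a-ol
Conditions: H2 (1 atm), [Ir(cod)(PCy3)(py)]PF6 (5 mol %), CH2Cl2, rt
Reagents that add atoms: none
Why: Hydroxyl-directed homogeneous hydrogenation, in which the cationic iridium centre binds the tertiary C5–OH and adds H2 to the C1=C10 alkene on that same α face, setting C10–H cis to the hydroxyl (cis-decalin) against the steric bias while the arene is inert.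

Step 7
Reactants: 12 (1R,2S,4aS,8aS)-1,2,5,5-tetramethyl-1-[(2,3,5,6-tetramethoxyphenyl)methyl]decahydronaphthalen-4a-ol
Product: 13 3-{[(1R,2S,4aS,8aS)-4a-hydroxy-1,2,5,5-tetramethyldecahydronaphthalen-1-yl]methyl}-2,5-dimethoxycyclohexa-2,5-diene-1,4-dione
Conditions: (NH4)2Ce(NO3)6 (2.5 equiv), MeCN/H2O, 0 °C
Reagents that add atoms: water, O
Why: Oxidative demethylation of a para-dimethoxyarene by tetravalent cerium (arene radical cation, ipso attack of water, loss of methanol) gives the 2,5-dimethoxy-1,4-benzoquinone, both para pairs leading to the same quinone, while the tertiary alcohol and the saturated decalin are inert at 0 °C.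

Step 8
Reactants: 13 3-{[(1R,2S,4aS,8aS)-4a-hydroxy-1,2,5,5-tetramethyldecahydronaphthalen-1-yl]methyl}-2,5-dimethoxycyclohexa-2,5-diene-1,4-dione
Product: 14 2-hydroxy-3-{[(1R,2S,4aS,8aS)-4a-hydroxy-1,2,5,5-tetramethyldecahydronaphthalen-1-yl]methyl}-5-methoxycyclohexa-2,5-diene-1,4-dione (CNP0209468.1)
Conditions: KOH, MeOH/H2O, rt; then dilute aq. HCl to pH 3
Reagents that add atoms: potassium hydroxide, [K+].[OH-]
Why: Vinylogous ester hydrolysis by addition–elimination of hydroxide at the methoxy-bearing quinone carbon next to the alkyl group, the selectivity used for 2-hydroxy-5-methoxy-3-alkylquinones of the ilimaquinone family, after which the vinylogous carboxylate resists further attack and no stereocentre is affected.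

**Compound list**
1 | (+)-sclareolide, (3aR,5aS,9aS,9bR)-3a,6,6,9a-tetramethyldecahydronaphtho[2,1-b]furan-2(1H)-one | O=C1C[C@H]2[C@](C)(O1)CC[C@H]3C(C)(C)CCC[C@]23C | starting material
2 | sclareolide lactol, (3aR,5aS,9aS,9bR)-3a,6,6,9a-tetramethyldodecahydronaphtho[2,1-b]furan-2-ol (anomer mixture) | OC1C[C@H]2[C@](C)(O1)CC[C@H]3C(C)(C)CCC[C@]23C | intermediate
3 | lactol hypoiodite (O–I derivative of 2) | IOC1C[C@H]2[C@](C)(O1)CC[C@H]3C(C)(C)CCC[C@]23C | intermediate
4 | (1R,2R,4aS,8aS)-1-(iodomethyl)-2,5,5,8a-tetramethyldecahydronaphthalen-2-yl formate (11-iodo-drim-8α-yl formate) | O=CO[C@]1(C)CC[C@H]2C(C)(C)CCC[C@]2(C)[C@H]1CI | intermediate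
5 | 1,2,4,5-tetramethoxybenzene | COc1cc(OC)c(OC)cc1OC | starting material
6 | (2,3,5,6-tetramethoxyphenyl)lithium | [Li]c1c(OC)c(OC)cc(OC)c1OC | intermediate
7 | (2,3,5,6-tetramethoxyphenyl)zinc chloride | Cl[Zn]c1c(OC)c(OC)cc(OC)c1OC | intermediate
8 | (1R,2R,4aS,8aS)-2,5,5,8a-tetramethyl-1-[(2,3,5,6-tetramethoxyphenyl)methyl]decahydronaphthalen-2-yl formate | O=CO[C@]1(C)CC[C@H]2C(C)(C)CCC[C@]2(C)[C@H]1Cc1c(OC)c(OC)cc(OC)c1OC | intermediate
9 | 1,2,4,5-tetramethoxy-3-{[(1R,2S)-1,2,5,5-tetramethyl-1,2,3,4,5,6,7,8-octahydronaphthalen-1-yl]methyl}benzene (C5=C10 alkene, 8β-Me, 9β-Me, 9α-CH2Ar) | COc1cc(OC)c(OC)c(C[C@]2(C)[C@@H](C)CCC3=C2CCCC3(C)C)c1OC | intermediate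
10 | (1R,2S,4aR)-4a-hydroperoxy-1,2,5,5-tetramethyl-1-[(2,3,5,6-tetramethoxyphenyl)methyl]-1,2,3,4,4a,5,6,7-octahydronaphthalene (OOH α, cis to the arylmethyl group; C1=C10 alkene) | COc1cc(OC)c(OC)c(C[C@]2(C)[C@@H](C)CC[C@]3(OO)C2=CCCC3(C)C)c1OC | intermediate
11 | (1R,2S,4aR)-1,2,5,5-tetramethyl-1-[(2,3,5,6-tetramethoxyphenyl)methyl]-1,2,3,4,4a,5,6,7-octahydronaphthalen-4a-ol (OH α; C1=C10 alkene) | COc1cc(OC)c(OC)c(C[C@]2(C)[C@@H](C)CC[C@]3(O)C2=CCCC3(C)C)c1OC | intermediate
12 | (1R,2S,4aS,8aS)-1,2,5,5-tetramethyl-1-[(2,3,5,6-tetramethoxyphenyl)methyl]decahydronaphthalen-4a-ol (5α-OH, 10α-H, cis-decalin) | COc1cc(OC)c(OC)c(C[C@]2(C)[C@@H](C)CC[C@]3(O)[C@H]2CCCC3(C)C)c1OC | intermediate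
13 | 3-{[(1R,2S,4aS,8aS)-4a-hydroxy-1,2,5,5-tetramethyldecahydronaphthalen-1-yl]methyl}-2,5-dimethoxycyclohexa-2,5-diene-1,4-dione | COC1=CC(=O)C(OC)=C(C[C@]2(C)[C@@H](C)CC[C@]3(O)[C@H]2CCCC3(C)C)C1=O | intermediate
14 | 2-hydroxy-3-{[(1R,2S,4aS,8aS)-4a-hydroxy-1,2,5,5-tetramethyldecahydronaphthalen-1-yl]methyl}-5-methoxycyclohexa-2,5-diene-1,4-dione (CNP0209468.1) | COC1=CC(=O)C(O)=C(C[C@]2(C)[C@@H](C)CC[C@]3(O)[C@H]2CCCC3(C)C)C1=O | target

**Step count and risks**
Total step count: 8. Longest linear sequence: 8 steps (1 → 14); the arylzinc partner is generated in the flask of step 3 from commercial 5.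

Three steps most likely to fail:

Step 4 (the proposed new step). The formate may not ionise cleanly, the cascade may stall at the C7/C8(12) alkenes, or it may run on to attack an ortho-methoxy group. The fallback uses known chemistry and sets out from 8. Methanolysis of the formate (K2CO3, MeOH, rt) gives the tertiary alcohol (1R,2R,4aS,8aS)-2,5,5,8a-tetramethyl-1-[(2,3,5,6-tetramethoxyphenyl)methyl]decahydronaphthalen-2-ol F1. Dehydration (SOCl2, pyridine, −30 °C) gives mainly the exocyclic alkene 1,2,4,5-tetramethoxy-3-{[(1S,4aS,8aS)-5,5,8a-trimethyl-2-methylidenedecahydronaphthalen-1-yl]methyl}benzene F2; its endocyclic isomers converge in the next operation. BF3·OEt2 in CH2Cl2 at −50 °C, the established rearrangement of such 8(12)-alkenes, then returns to the route at 9.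

Step 5. Hydrogen abstraction from C6 would place the oxygen on C10, and attack from the β face would give the C5 epimer; both selectivities rest on conformational arguments, not on a tether. The fallback sets out from 9 and replaces the ene/hydrogenation pair by one concerted syn addition. Hydroboration with BH3·THF (THF, 45 °C), boron going to the less encumbered C5, gives the tertiary alkylborane 4aα-(dihydroboryl)-1,2,5,5-tetramethyl-1-[(2,3,5,6-tetramethoxyphenyl)methyl]decahydronaphthalene F3, which is oxidised in the same flask (NaOH, H2O2, 0 °C → rt). This comes back to the route at 12 and bypasses 11 and step 6.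

Step 3. Coupling a β-branched primary iodide with a doubly ortho-substituted arylzinc may be slow and give reduction or the C9=C11 alkene. The fallback reverses the polarity and sets out from 4 and 5. Compound 5 is brominated (N-bromosuccinimide, MeCN, rt) to 3-bromo-1,2,4,5-tetramethoxybenzene F4. Zinc insertion into 4 (Zn dust, LiCl, THF, 40 °C) gives the alkylzinc iodide [(1R,2R,4aS,8aS)-2-(formyloxy)-2,5,5,8a-tetramethyldecahydronaphthalen-1-yl]methylzinc iodide F5. Negishi coupling of F5 with F4 under Pd(OAc)2/CPhos (THF, rt) comes back to the route at 8.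

**Further compounds**
F1 | step 4 | (1R,2R,4aS,8aS)-2,5,5,8a-tetramethyl-1-[(2,3,5,6-tetramethoxyphenyl)methyl]decahydronaphthalen-2-ol | O[C@]1(C)CC[C@H]2C(C)(C)CCC[C@]2(C)[C@H]1Cc1c(OC)c(OC)cc(OC)c1OC
F2 | step 4 | 1,2,4,5-tetramethoxy-3-{[(1S,4aS,8aS)-5,5,8a-trimethyl-2-methylidenedecahydronaphthalen-1-yl]methyl}benzene | C=C1CC[C@H]2C(C)(C)CCC[C@]2(C)[C@H]1Cc1c(OC)c(OC)cc(OC)c1OC
F3 | step 5 | 4aα-(dihydroboryl)-1,2,5,5-tetramethyl-1-[(2,3,5,6-tetramethoxyphenyl)methyl]decahydronaphthalene (BH2 cis to H8a and to the arylmethyl group) | COc1cc(OC)c(OC)c(C[C@]2(C)[C@@H](C)CC[C@]3(B)[C@H]2CCCC3(C)C)c1OC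
F4 | step 3 | 3-bromo-1,2,4,5-tetramethoxybenzene | COc1cc(OC)c(OC)c(Br)c1OC
F5 | step 3 | [(1R,2R,4aS,8aS)-2-(formyloxy)-2,5,5,8a-tetramethyldecahydronaphthalen-1-yl]methylzinc iodide | O=CO[C@]1(C)CC[C@H]2C(C)(C)CCC[C@]2(C)[C@H]1C[Zn]I
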